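Assumption: the SMILES is read literally. Both oxiranes then carry their ring carbons cis and derive from a (1(10)Z,4Z)-diene. Atoms are labelled with germacrane numbers: C7 bears the isopropenyl group, and C3, C8 and C9 bear the angelate, senecioate and acetate.

## Retrosynthetic overview

1. 26 comes from 22 by late guided oxidations. These are the C4–C5 oxirane (peracid, anti to 3-OAng), the 9-OAc and the C1–C10 oxirane (V/t-BuOOH, syn to 9-OH). The 3-OAng comes from a CBS alcohol.
2. The ten-membered carbocycle 17 comes from the seven-membered lactone 12 by ring expansion. A (Z)-alkenyllithium takes the acyl carbon from O8 to C4 (new C3–C4 bond), and the freed 8-alkoxide is capped as the senecioate.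
3. 12 comes from diol 8 by but-3-enoate formation and RCM (C1=C10, Z by ring size). The 9-OH and the C7 isopropenyl group are masked together as a bromoether.
4. 8 comes from (S)-5-(hydroxymethyl)butenolide 1 by anti cuprate addition (C7), Felkin addition (C9) and lactol iodo-olefination (Z C4=C5).
5. Ring order: butenolide (bought), oxolane (step 6), oxepinone (step 8), cyclodecadienone (step 9), oxolane reopened (step 12), two oxiranes (steps 13 and 15).

## Route

Step 1
Reactants: 1 (S)-5-(hydroxymethyl)furan-2(5H)-one; 2 isopropenylmagnesium bromide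
Product: 4 (4R,5S)-5-(hydroxymethyl)-4-(prop-1-en-2-yl)oxolan-2-one, via bis-silylated ketene acetal 3 (not isolated)
Conditions: 2 (3 equiv), CuBr·SMe2 (20 mol %), Me3SiCl (3 equiv), THF, −78 °C; then 1 M HCl
Reagents that add atoms: none
Why: Copper-catalysed, Me3SiCl-accelerated conjugate addition to a butenolide; the reagent adds to the ring face anti to the C8 CH2O substituent, which sets C7 trans to it.

Step 2
Reactants: 4
Product: 5 (2S,3R)-5-oxo-3-(prop-1-en-2-yl)oxolane-2-carbaldehyde
Conditions: Dess–Martin periodinane, CH2Cl2, 0 °C to rt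
Reagents that add atoms: none
Why: Dess–Martin oxidation is neutral and fast, so the α-oxygenated aldehyde forms without epimerising C8 or moving the isopropenyl double bond; no new stereocentre.

Step 3
Reactants: 5; 2 isopropenylmagnesium bromide
Product: 6 (4R,5S)-5-[(1R)-1-hydroxy-2-methylprop-2-en-1-yl]-4-(prop-1-en-2-yl)oxolan-2-one
Conditions: 2 (1.1 equiv), THF, −78 °C; aq NH4Cl
Reagents that add atoms: none
Why: Grignard 1,2-addition under polar Felkin–Anh control; at −78 °C the aldehyde outruns the lactone, and the poorly chelating O8 stands anti to the nucleophile, which gives the 8,9-anti carbinol and sets C9.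

Step 4
Reactants: 6
Product: 7 (4R,5S)-5-[(1R)-1-hydroxy-2-methylprop-2-en-1-yl]-4-(prop-1-en-2-yl)oxolan-2-ol (anomers)
Conditions: i-Bu2AlH (2.2 equiv), CH2Cl2, −78 °C; aq Rochelle salt
Reagents that add atoms: none
Why: Partial lactone reduction; the tetrahedral aluminate survives at −78 °C and gives the lactol on work-up, as an anomer mixture whose centre is lost in step 5.

Step 5
Reactants: 7
Product: 8 (3R,4S,5R,7Z)-8-iodo-2-methyl-5-(prop-1-en-2-yl)nona-1,7-diene-3,4-diol
Conditions: EtPPh3I, n-BuLi, THF, rt; I2, −78 °C; NaN(SiMe3)2, −20 °C; then 7, −78 to −20 °C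
Reagents that add atoms: ethyltriphenylphosphonium iodide CC[P+](c1ccccc1)(c1ccccc1)c1ccccc1.[I-]; iodine [I][I]
Why: Stork–Zhao-type Wittig olefination; the unstabilised α-iodo ylide olefinates the lactol carbon C5 through a kinetic cis-oxaphosphetane, which puts iodine cis to the chain (Z C4=C5) and frees 8-OH.

Step 6
Reactants: 8
Product: 9 (2R,3S,4S)-5-(bromomethyl)-4-[(2Z)-3-iodobut-2-en-1-yl]-5-methyl-2-(prop-1-en-2-yl)oxolan-3-ol (C11 epimers)
Conditions: NBS (1.05 equiv), CH2Cl2, −20 °C
Reagents that add atoms: N-bromosuccinimide O=C1CCC(=O)N1Br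
Why: Bromoetherification (5-exo-trig, Markovnikov); only 9-OH can reach a bromonium ion through a five-membered ring (on the C7 isopropenyl group), so one step masks 9-OH and the alkene that would compete in step 8, and the new quaternary C11 is an epimer mixture erased in step 12.

Step 7
Reactants: 9; 10 but-3-enoic acid
Product: 11 but-3-enoate of 9 at O8
Conditions: 10, DCC, DMAP (5 mol %), CH2Cl2, 0 °C
Reagents that add atoms: none
Why: Steglich esterification of the only free hydroxyl (8-OH); low temperature and catalytic DMAP keep the but-3-enoate unconjugated.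

Step 8
Reactants: 11
Product: 12 oxolane-fused oxepinone (lactone ring O8–C3(=O)–C2–C1=C10(Me)–C9–C8; 7S,8S,9R; iodobutenyl chain on C7)
Conditions: second-generation Hoveyda–Grubbs catalyst (10 mol %), 1,4-benzoquinone (20 mol %), toluene (2 mM), 80 °C
Reagents that add atoms: none
Why: Ring-closing metathesis; only one 1,1-disubstituted alkene is left, the iodoalkene is inert, and a seven-membered ring can hold only the Z alkene, which fixes C1=C10.

Step 9
Reactants: 12; 13 3-methylbut-2-enoyl chloride (senecioyl chloride)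
Product: 17 (1(10)Z,4Z,7S,8S,9R)-12-bromo-9,11-epoxy-3-oxogermacra-1(10),4-dien-8-yl 3-methylbut-2-enoate, via alkenyllithium 14 (not isolated), via bridged lithium hemiketalate 15 (not isolated), via ring-expanded lithium alkoxide 16 (not isolated)
Conditions: t-BuLi (2.05 equiv), THF/Et2O/pentane 4:1:1 (2 mM), −100 °C, 10 min; −78 °C, 1 h; then 13 (1.5 equiv), −78 to −20 °C
Reagents that add atoms: none
Why: Proposed new method: iodine–lithium exchange on the (Z)-iodoalkene is faster than attack of t-BuLi on the ester, the α-protons or the neopentyl bromide, and it keeps the alkene geometry; the alkenyllithium C4 hangs from C7 next to C8, so it reaches the lactone carbonyl C3 through a seven-membered transition state; the bridged hemiketalate 15 can only collapse by expelling the C8 alkoxide, which moves the acyl carbon from O8 to C4, forms C3–C4 and turns the seven-membered lactone into the ten-membered (Z,Z)-dienone (C4–C7 enter the ring, O8 leaves it) without touching C7–C9; capping 16 at once as the senecioate blocks return to the hemiketal and transannular oxa-Michael addition; the closest known reaction types are Parham-type cyclisation, SmI2-promoted intramolecular nucleophilic acyl substitution of iodoalkyl lactones and anionic O-to-C acyl migration, none of which has been shown with an alkenyllithium or for a medium-ring carbocycle.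

Step 10
Reactants: 17
Product: 18 (3S)-alcohol of 17 (1(10)Z,4Z,3S,7S,8S,9R)
Conditions: (R)-Me-CBS (0.3 equiv), catecholborane (2 equiv), toluene, −78 to −40 °C; MeOH, aq NaHCO3
Reagents that add atoms: none
Why: Corey–Bakshi–Shibata reduction; the α-methylalkenyl side acts as the large group and C2H2 as the small one, so the (R)-catalyst delivers hydride under reagent control to set C3 as S, and catecholborane leaves the alkenes alone.

Step 11
Reactants: 18; 19 angelic acid ((Z)-2-methylbut-2-enoic acid)
Product: 21 3-angelate of 18, via mixed anhydride 20 (not isolated)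
Conditions: 19, 2,4,6-trichlorobenzoyl chloride, Et3N, toluene, rt; then 18, 60 °C
Reagents that add atoms: none
Why: Yamaguchi-type mixed-anhydride esterification run without DMAP; this acylates O3 with retention at C3 and avoids angelate-to-tiglate isomerisation.

Step 12
Reactants: 21
Product: 22 (1(10)Z,4Z,3S,7R,8S,9R)-3-angeloyloxy-9-hydroxygermacra-1(10),4,11-trien-8-yl 3-methylbut-2-enoate
Conditions: Zn dust, NH4Cl, EtOH, 70 °C
Reagents that add atoms: none
Why: Boord-type reductive β-elimination; zinc inserts into the C–Br bond and expels the β-alkoxide, which returns the isopropenyl group and 9-OH in one step without touching the esters or C7–C9.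

Step 13
Reactants: 22
Product: 23 1,10-epoxide of 22 (oxirane oxygen syn to 9-OH; C1 and C10 as in 26)
Conditions: VO(acac)2 (5 mol %), t-BuOOH (1.5 equiv, decane), CH2Cl2, 0 °C
Reagents that add atoms: tert-butyl hydroperoxide CC(C)(C)OO
Why: Vanadium-catalysed hydroxyl-directed epoxidation; only C1=C10 has a free allylic hydroxyl, and in medium-ring (Z)-allylic alcohols the metal-bound peroxide is delivered syn to that hydroxyl, which sets C1 and C10.

Step 14
Reactants: 23; 24 acetic anhydride
Product: 25 9-acetate of 23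
Conditions: 24, pyridine, DMAP (5 mol %), CH2Cl2, 0 °C
Reagents that add atoms: none
Why: Standard acetylation of the only free hydroxyl; the mild base leaves oxirane, angelate and senecioate untouched.

Step 15
Reactants: 25
Product: 26 target CNP0276917.1 (1R,3S,4S,5S,7R,8S,9S,10R)
Conditions: mCPBA (1.05 equiv), CH2Cl2, −20 to 0 °C
Reagents that add atoms: 3-chloroperoxybenzoic acid O=C(OO)c1cccc(Cl)c1
Why: Prilezhaev epoxidation; C4=C5 is the only electron-rich trisubstituted alkene left (the isopropenyl group reacts more slowly and the enoates are inert), and the peracid attacks its outer face anti to the allylic angelate, the usual trans outcome for medium-ring (Z)-allylic systems, which sets C4 and C5.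

## Compound list

1 | (S)-5-(hydroxymethyl)furan-2(5H)-one | O=C1C=C[C@H](O1)CO | starting material
2 | isopropenylmagnesium bromide | C=C(C)[Mg]Br | starting material
3 | bis-silylated ketene acetal of 4 | C=C(C)[C@H]1C=C(O[Si](C)(C)C)O[C@@H]1CO[Si](C)(C)C | intermediate
4 | (4R,5S)-5-(hydroxymethyl)-4-(prop-1-en-2-yl)oxolan-2-one | C=C(C)[C@H]1CC(=O)O[C@@H]1CO | intermediate
5 | (2S,3R)-5-oxo-3-(prop-1-en-2-yl)oxolane-2-carbaldehyde | C=C(C)[C@H]1CC(=O)O[C@@H]1C=O | intermediate
6 | (4R,5S)-5-[(1R)-1-hydroxy-2-methylprop-2-en-1-yl]-4-(prop-1-en-2-yl)oxolan-2-one | C=C(C)[C@H]1CC(=O)O[C@@H]1[C@H](O)C(C)=C | intermediate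
7 | lactol of 6 (anomers) | C=C(C)[C@H]1CC(O)O[C@@H]1[C@H](O)C(C)=C | intermediate
8 | (3R,4S,5R,7Z)-8-iodo-2-methyl-5-(prop-1-en-2-yl)nona-1,7-diene-3,4-diol | C=C(C)[C@@H](C/C=C(/C)I)[C@H](O)[C@H](O)C(C)=C | intermediate
9 | (2R,3S,4S)-5-(bromomethyl)-4-[(2Z)-3-iodobut-2-en-1-yl]-5-methyl-2-(prop-1-en-2-yl)oxolan-3-ol (C11 epimers) | C=C(C)[C@H]1OC(C)(CBr)[C@@H](C/C=C(/C)I)[C@@H]1O | intermediate
10 | but-3-enoic acid | C=CCC(=O)O | starting material
11 | but-3-enoate of 9 | C=C(C)[C@H]1OC(C)(CBr)[C@@H](C/C=C(/C)I)[C@@H]1OC(=O)CC=C | intermediate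
12 | oxolane-fused oxepinone lactone | CC1=CCC(=O)O[C@@H]2[C@@H]1OC(C)(CBr)[C@H]2C/C=C(/C)I | intermediate
13 | 3-methylbut-2-enoyl chloride | CC(C)=CC(=O)Cl | starting material
14 | alkenyllithium from 12 | CC1=CCC(=O)O[C@@H]2[C@@H]1OC(C)(CBr)[C@H]2C/C=C(/C)[Li] | intermediate
15 | bridged lithium hemiketalate (O8 bridges C3 and C8) | BrCC2(C)[C@H]1C/C=C(/C)C3([O-])C/C=C(/C)[C@@H](O2)[C@H]1O3.[Li+] | intermediate
16 | ring-expanded lithium C8 alkoxide | BrCC2(C)[C@H]1C/C=C(/C)C(=O)C/C=C(/C)[C@@H](O2)[C@H]1[O-].[Li+] | intermediate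
17 | (1(10)Z,4Z,7S,8S,9R)-12-bromo-9,11-epoxy-3-oxogermacra-1(10),4-dien-8-yl 3-methylbut-2-enoate | BrCC2(C)[C@H]1C/C=C(/C)C(=O)C/C=C(/C)[C@@H](O2)[C@H]1OC(=O)C=C(C)C | intermediate
18 | (3S)-alcohol of 17 | BrCC2(C)[C@H]1C/C=C(/C)[C@@H](O)C/C=C(/C)[C@@H](O2)[C@H]1OC(=O)C=C(C)C | intermediate
19 | angelic acid | C/C=C(/C)C(=O)O | starting material
20 | angelic 2,4,6-trichlorobenzoic anhydride | C/C=C(/C)C(=O)OC(=O)c1c(Cl)cc(Cl)cc1Cl | intermediate
21 | 3-angelate of 18 | BrCC2(C)[C@H]1C/C=C(/C)[C@@H](OC(=O)/C(C)=C\C)C/C=C(/C)[C@@H](O2)[C@H]1OC(=O)C=C(C)C | intermediate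
22 | (1(10)Z,4Z,3S,7R,8S,9R)-3-angeloyloxy-9-hydroxygermacra-1(10),4,11-trien-8-yl 3-methylbut-2-enoate | C=C(C)[C@H]1C/C=C(/C)[C@@H](OC(=O)/C(C)=C\C)C/C=C(/C)[C@@H](O)[C@H]1OC(=O)C=C(C)C | intermediate
23 | 1,10-epoxide of 22 (syn to 9-OH) | C=C(C)[C@H]1C/C=C(/C)[C@@H](OC(=O)/C(C)=C\C)C[C@H]2O[C@@]2(C)[C@@H](O)[C@H]1OC(=O)C=C(C)C | intermediate
24 | acetic anhydride | CC(=O)OC(C)=O | starting material
25 | 9-acetate of 23 | C=C(C)[C@H]1C/C=C(/C)[C@@H](OC(=O)/C(C)=C\C)C[C@H]2O[C@@]2(C)[C@@H](OC(C)=O)[C@H]1OC(=O)C=C(C)C | intermediate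
26 | CNP0276917.1 | C=C(C)[C@H]1C[C@@H]2O[C@]2(C)[C@@H](OC(=O)/C(C)=C\C)C[C@H]2O[C@@]2(C)[C@@H](OC(C)=O)[C@H]1OC(=O)C=C(C)C | target

## Step count and weak points

Total step count: 15. Longest linear sequence: 15 steps from 1. All other building blocks are bought.

**Step 9 (new ring expansion).**
- Risks: proton transfer from C2 to the alkenyllithium, a persistent hemiketalate, and transannular oxa-Michael addition of the C8 alkoxide.
- The fallback uses known chemistry; it sets out from 12 and comes back at 17.
- i-Bu2AlH at −78 °C reduces the lactone to the hydroxy aldehyde F1, which equilibrates with its seven-membered lactol.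
- CrCl2 with catalytic NiCl2 in DMSO then closes C3–C4 by intramolecular Nozaki–Hiyama–Kishi coupling, giving the ten-membered diol F2 as C3 epimers.
- MnO2 oxidises only the allylic C3 alcohol to the hydroxy dienone F3.
- Acylation of F3 by 13 in pyridine gives 17.

**Step 5 (iodo-olefination of a lactol that carries free hydroxyls).**
- Risks: slow lactol opening and decay of the fragile α-iodo ylide.
- The fallback sets out from 7 and comes back at 8.
- (Dibromomethyl)triphenylphosphonium bromide with t-BuOK tolerates free hydroxyls and gives the 1,1-dibromoalkene diol F4.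
- Negishi coupling with MeZnCl and Pd(PPh3)4 replaces only the bromine trans to the chain, giving the (Z)-bromoalkene diol F5.
- CuI, NaI and trans-N,N'-dimethylcyclohexane-1,2-diamine in dioxane exchange bromine for iodine with retention, giving 8.

**Step 15 (facial selectivity of the last epoxidation).**
- Risk: the peracid may prefer the face syn to the angelate.
- The fallback sets out from 25 and comes back at 26.
- NBS in aqueous DME forms the bromonium ion on the exposed face, and water opens it at the tertiary C4 from the other face, giving the bromohydrin F6.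
- DBU in CH2Cl2 closes the oxirane with inversion at C5, which places oxygen on the face opposite to direct peracid attack and gives 26.

Further compounds
F1 | step 9 | hydroxy aldehyde from 12 (C3 aldehyde, free 8-OH) | BrCC2(C)[C@@H](C/C=C(/C)I)[C@H](O)[C@H](O2)/C(C)=C\CC=O
F2 | step 9 | 12-bromo-9,11-epoxygermacra-1(10)Z,4Z-diene-3,8-diol (C3 epimers) | BrCC2(C)[C@H]1C/C=C(/C)C(O)C/C=C(/C)[C@@H](O2)[C@H]1O
F3 | step 9 | 12-bromo-9,11-epoxy-8-hydroxygermacra-1(10)Z,4Z-dien-3-one | BrCC2(C)[C@H]1C/C=C(/C)C(=O)C/C=C(/C)[C@@H](O2)[C@H]1O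
F4 | step 5 | (3R,4S,5R)-8,8-dibromo-2-methyl-5-(prop-1-en-2-yl)octa-1,7-diene-3,4-diol | C=C(C)[C@@H](CC=C(Br)Br)[C@H](O)[C@H](O)C(C)=C
F5 | step 5 | (3R,4S,5R,7Z)-8-bromo-2-methyl-5-(prop-1-en-2-yl)nona-1,7-diene-3,4-diol | C=C(C)[C@@H](C/C=C(/C)Br)[C@H](O)[C@H](O)C(C)=C
F6 | step 15 | 5-bromo-4-hydroxy bromohydrin of 25 | C=C(C)[C@H]1C[C@@H](Br)[C@@](O)(C)[C@@H](OC(=O)/C(C)=C\C)C[C@H]2O[C@@]2(C)[C@@H](OC(C)=O)[C@H]1OC(=O)C=C(C)C
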